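**Plan**

1. Ring C is a 4-pyranone: its C4 carbonyl lies between ring A carbon C4a and the C3=C2 unit that carries ring B, and O1 is a ring A phenol oxygen. It is therefore cut at C4a–C4, C4–C3 and O1–C2 into an ortho-iodophenol (ring A), CO (C4) and a ring B arylalkyne (C3≡C2).
2. Further cuts: the four phenolic O–Si bonds, the Cγ–O ester bond to p-coumaric acid, the Cα–Cβ bond (aldol of an aryloxyacetyl imide with protected vanillin), the ArO–CH2 ether bond and the alkyne carbon (homologation of the syringaldehyde formyl group).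
3. Forward: ring B (syringaldehyde) is first built into the alkyne with the complete side chain, ring A (phloroglucinol) is prepared as the iodophenol, ring C is closed last by carbonylative annulation, and a buffered fluoride step frees the four phenols.
4. Stereochemistry: an Evans syn aldol with (R)-4-benzyl-2-oxazolidinone sets Cβ (R, later S) and gives the threo (αS,βR) pair; a Mitsunobu inversion at Cα then gives the erythro (αR,βS) pair of the target. The E alkene comes from p-coumaric acid.
5. All phenols are carried as triisopropylsilyl (TIPS) ethers, so the last step needs neither acid (labile p-hydroxybenzylic Cα–OH) nor base or hydrogen (p-coumarate).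

Key step: step 13

Remark: Cα is the benzylic carbinol carbon, Cβ the aryloxy-bearing carbon and Cγ the acyloxymethylene carbon; the target SMILES is read as (αR,βS), which is the erythro series.

**Route**

Step 1
Reactants: 1 syringaldehyde
Product: 2 methyl (4-formyl-2,6-dimethoxyphenoxy)acetate
Conditions: BrCH2CO2Me, K2CO3, DMF, rt
Reagents that add atoms: methyl bromoacetate, COC(=O)CBr
Why: Williamson ether synthesis, in which the acidic para-formyl phenoxide displaces bromide from the primary α-bromo ester by SN2.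

Step 2
Reactants: 2 methyl (4-formyl-2,6-dimethoxyphenoxy)acetate
Product: 4 (4-ethynyl-2,6-dimethoxyphenoxy)acetic acid, via methyl ester alkyne 3 (not isolated)
Conditions: dimethyl (1-diazo-2-oxopropyl)phosphonate, K2CO3, MeOH, rt; then aq. LiOH, rt; 1 M HCl to pH 3
Reagents that add atoms: dimethyl (1-diazo-2-oxopropyl)phosphonate, CC(=O)C(=[N+]=[N-])P(=O)(OC)OC; LiOH, [Li+].[OH-]
Why: Ohira–Bestmann (Seyferth–Gilbert) homologation, in which methanolysis of the reagent frees the diazomethylphosphonate anion that turns the non-enolisable aryl aldehyde into the terminal alkyne, followed in the same flask by saponification of the methyl ester with aqueous LiOH.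

Step 3
Reactants: 4 (4-ethynyl-2,6-dimethoxyphenoxy)acetic acid; 5 (R)-4-benzyl-2-oxazolidinone
Product: 7 (R)-4-benzyl-3-[(4-ethynyl-2,6-dimethoxyphenoxy)acetyl]-2-oxazolidinone, via mixed pivalic anhydride 6 (not isolated)
Conditions: PivCl, Et3N, THF, −20 °C; then 5, LiCl, −20 °C → rt
Reagents that add atoms: none
Why: N-acylation of the oxazolidinone through the mixed pivalic anhydride under LiCl/Et3N activation, which needs no butyllithium and so leaves the acidic alkyne C–H untouched.

Step 4
Reactants: 8 vanillin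
Product: 9 3-methoxy-4-(triisopropylsilyloxy)benzaldehyde
Conditions: TIPSCl, imidazole, DMF, rt
Reagents that add atoms: triisopropylsilyl chloride, CC(C)[Si](Cl)(C(C)C)C(C)C
Why: Imidazole-promoted silylation of a phenol, giving an aryl TIPS ether that should tolerate the boron triflate, borohydride, Mitsunobu and amine conditions that follow.

Step 5
Reactants: 7 (R)-4-benzyl-3-[(4-ethynyl-2,6-dimethoxyphenoxy)acetyl]-2-oxazolidinone; 9 3-methoxy-4-(triisopropylsilyloxy)benzaldehyde
Product: 11 (R)-4-benzyl-3-[(2R,3S)-2-(4-ethynyl-2,6-dimethoxyphenoxy)-3-hydroxy-3-[3-methoxy-4-(triisopropylsilyloxy)phenyl]propanoyl]-2-oxazolidinone (threo), via dibutylboron Z-enolate 10 (not isolated)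
Conditions: Bu2BOTf, iPr2NEt, CH2Cl2, −78 → 0 °C; then 9, −78 → 0 °C; pH 7 buffer, MeOH, 30% H2O2, 0 °C
Reagents that add atoms: none
Why: Evans syn aldol reaction: the Z-boron enolate 10 adds to 9 through a closed chair (Zimmerman–Traxler) transition state on the enolate face remote from the benzyl group of the (R)-auxiliary, which sets Cβ in the configuration required by the target and Cα syn to it, that is the threo (αS,βR) pair.

Step 6
Reactants: 11 threo aldol imide
Product: 12 (1S,2S)-2-(4-ethynyl-2,6-dimethoxyphenoxy)-1-[3-methoxy-4-(triisopropylsilyloxy)phenyl]propane-1,3-diol (threo)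
Conditions: LiBH4, THF, H2O (1 equiv), 0 °C
Reagents that add atoms: none
Why: Reductive cleavage of the N-acyloxazolidinone by hydride attack at the exocyclic carbonyl, which releases the Cγ primary alcohol and the recoverable auxiliary without touching either stereocentre.

Step 7
Reactants: 13 p-coumaric acid
Product: 15 (E)-3-[4-(triisopropylsilyloxy)phenyl]prop-2-enoic acid, via bis-TIPS coumarate 14 (not isolated)
Conditions: TIPSCl (2.2 equiv), imidazole, DMF, rt; then K2CO3, THF/MeOH/H2O, 0 °C → rt; 1 M HCl to pH 4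
Reagents that add atoms: triisopropylsilyl chloride, CC(C)[Si](Cl)(C(C)C)C(C)C
Why: Double silylation followed by selective hydrolysis of the silyl ester, which is far more labile to aqueous carbonate than the aryl TIPS ether.

Step 8
Reactants: 12 threo diol; 15 (E)-3-[4-(triisopropylsilyloxy)phenyl]prop-2-enoic acid
Product: 16 (2S,3S)-2-(4-ethynyl-2,6-dimethoxyphenoxy)-3-hydroxy-3-[3-methoxy-4-(triisopropylsilyloxy)phenyl]propyl (E)-3-[4-(triisopropylsilyloxy)phenyl]prop-2-enoate (threo)
Conditions: EDC·HCl, DMAP (cat.), CH2Cl2, −10 → 0 °C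
Reagents that add atoms: none
Why: Steglich-type carbodiimide esterification, selective because the unhindered primary Cγ hydroxyl acylates much faster than the secondary benzylic hydroxyl next to the bulky 2,6-dimethoxyaryloxy group.

Step 9
Reactants: 16 threo γ-coumarate alcohol
Product: 17 (2S,3R)-3-(chloroacetoxy)-2-(4-ethynyl-2,6-dimethoxyphenoxy)-3-[3-methoxy-4-(triisopropylsilyloxy)phenyl]propyl (E)-3-[4-(triisopropylsilyloxy)phenyl]prop-2-enoate (erythro)
Conditions: ClCH2CO2H, PPh3, DIAD, toluene, −20 → 0 °C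
Reagents that add atoms: chloroacetic acid, OC(=O)CCl
Why: Mitsunobu reaction: the oxyphosphonium ion of the secondary benzylic alcohol is displaced by chloroacetate (an acid of pKa about 2.9, suited to hindered alcohols) in an SN2 process, so that Cα is inverted from S to R while Cβ is untouched, turning the threo into the erythro (αR,βS) series; toluene and low temperature are chosen to disfavour ionisation.

Step 10
Reactants: 17 erythro chloroacetate
Product: 18 (2S,3R)-2-(4-ethynyl-2,6-dimethoxyphenoxy)-3-hydroxy-3-[3-methoxy-4-(triisopropylsilyloxy)phenyl]propyl (E)-3-[4-(triisopropylsilyloxy)phenyl]prop-2-enoate (erythro)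
Conditions: thiourea, NaHCO3, EtOH/THF, 45 °C
Reagents that add atoms: none
Why: Chemoselective dechloroacetylation, in which thiourea is S-alkylated by the α-chloro ester and the isothiouronium group then cyclises onto the ester carbonyl, freeing the Cα alcohol with retention (its C–O bond is not broken) while the conjugated coumarate and the aryl silyl ethers are not attacked.

Step 11
Reactants: 19 phloroglucinol
Product: 20 3,5-bis(triisopropylsilyloxy)phenol
Conditions: TIPSCl (2.0 equiv), imidazole, DMF, 0 °C → rt; chromatography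
Reagents that add atoms: triisopropylsilyl chloride, CC(C)[Si](Cl)(C(C)C)C(C)C
Why: Statistical silylation of the threefold-symmetric triol, which can give only one bis-ether, to be separated from mono- and tris-silylated material.

Step 12
Reactants: 20 3,5-bis(triisopropylsilyloxy)phenol
Product: 21 2-iodo-3,5-bis(triisopropylsilyloxy)phenol
Conditions: NIS (1.0 equiv), CH2Cl2, −40 → 0 °C, dark
Reagents that add atoms: N-iodosuccinimide, O=C1CCC(=O)N1I
Why: Electrophilic aromatic iodination directed by the free hydroxyl, the strongest donor, to its ortho position (C2 and C6 are equivalent), because the para position is buried between two triisopropylsilyloxy groups.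

Step 13
Reactants: 21 2-iodo-3,5-bis(triisopropylsilyloxy)phenol; 18 erythro ring B alkyne
Product: 24 (2S,3R)-2-{4-[5,7-bis(triisopropylsilyloxy)-4-oxo-4H-chromen-2-yl]-2,6-dimethoxyphenoxy}-3-hydroxy-3-[3-methoxy-4-(triisopropylsilyloxy)phenyl]propyl (E)-3-[4-(triisopropylsilyloxy)phenyl]prop-2-enoate, via hydroxyaryl ynone 22 (not isolated), via enaminone 23 (not isolated)
Conditions: PdCl2(PPh3)2 (5 mol %), CO (5 bar), Et2NH, DMF, 60 °C
Reagents that add atoms: carbon monoxide, [C-]#[O+]
Why: The divalent palladium of PdCl2(PPh3)2 is reduced in situ to zerovalent palladium, which inserts into the C–I bond of 21; CO insertion gives an aroylpalladium iodide, the amine-deprotonated terminal alkyne of 18 replaces iodide, and reductive elimination forms C4a–C4 and C4–C3 in the ortho-hydroxyaryl ynone 22. Diethylamine then adds to the β-carbon of the ynone to give enaminone 23, and the ring A hydroxyl attacks that same carbon and expels the amine, forming O1–C2. The closest known reaction type is the carbonylative Sonogashira annulation of ortho-iodophenols with terminal arylalkynes to flavones in a secondary amine medium. Ring C closes in the 6-endo mode (oxa-Michael addition–elimination at C2 of the enaminone); no stereocentre is created, and Cα and Cβ, being neither enolisable nor allylic, should pass through unchanged. The step needs carbonylative rather than direct coupling and flavone rather than aurone closure: the absence of copper and the CO pressure favour the ynone, and after amine addition only the β-carbon (C2) is electrophilic, so the single free ortho-hydroxyl of 21 can close only the six-membered ring. The free Cα hydroxyl and the coumarate ester are much poorer partners for the aroylpalladium and for diethylamine than the alkyne at 60 °C and should stay intact.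

Step 14
Reactants: 24 tetra-O-TIPS flavone
Product: 25 (2S,3R)-2-[4-(5,7-dihydroxy-4-oxo-4H-chromen-2-yl)-2,6-dimethoxyphenoxy]-3-hydroxy-3-(4-hydroxy-3-methoxyphenyl)propyl (E)-3-(4-hydroxyphenyl)prop-2-enoate (target)
Conditions: TBAF, AcOH (1:1), THF, 0 °C → rt
Reagents that add atoms: none
Why: Fluoride-driven cleavage of the four aryl silyl ethers, buffered with acetic acid so that neither the coumarate ester nor the p-hydroxybenzylic alcohol is exposed to base or to strong acid.

**Compound list**

1 | syringaldehyde (4-hydroxy-3,5-dimethoxybenzaldehyde) | COc1cc(C=O)cc(OC)c1O | starting material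
2 | methyl (4-formyl-2,6-dimethoxyphenoxy)acetate | COC(=O)COc1c(OC)cc(C=O)cc1OC | intermediate
3 | methyl (4-ethynyl-2,6-dimethoxyphenoxy)acetate (not isolated) | COC(=O)COc1c(OC)cc(C#C)cc1OC | intermediate
4 | (4-ethynyl-2,6-dimethoxyphenoxy)acetic acid | OC(=O)COc1c(OC)cc(C#C)cc1OC | intermediate
5 | (R)-4-benzyl-2-oxazolidinone | O=C1N[C@H](Cc2ccccc2)CO1 | starting material
6 | (4-ethynyl-2,6-dimethoxyphenoxy)acetic pivalic anhydride (not isolated) | CC(C)(C)C(=O)OC(=O)COc1c(OC)cc(C#C)cc1OC | intermediate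
7 | (R)-4-benzyl-3-[(4-ethynyl-2,6-dimethoxyphenoxy)acetyl]-2-oxazolidinone | O=C(COc1c(OC)cc(C#C)cc1OC)N1C(=O)OC[C@H]1Cc1ccccc1 | intermediate
8 | vanillin | COc1cc(C=O)ccc1O | starting material
9 | 3-methoxy-4-(triisopropylsilyloxy)benzaldehyde | COc1cc(C=O)ccc1O[Si](C(C)C)(C(C)C)C(C)C | intermediate
10 | (R)-4-benzyl-3-[(Z)-1-(dibutylboryloxy)-2-(4-ethynyl-2,6-dimethoxyphenoxy)ethenyl]-2-oxazolidinone, the Z-boron enolate of 7 (not isolated) | CCCCB(CCCC)O/C(=C\Oc1c(OC)cc(C#C)cc1OC)N1C(=O)OC[C@H]1Cc1ccccc1 | intermediate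
11 | (R)-4-benzyl-3-[(2R,3S)-2-(4-ethynyl-2,6-dimethoxyphenoxy)-3-hydroxy-3-[3-methoxy-4-(triisopropylsilyloxy)phenyl]propanoyl]-2-oxazolidinone (threo) | COc1cc([C@H](O)[C@H](C(=O)N2C(=O)OC[C@H]2Cc2ccccc2)Oc2c(OC)cc(C#C)cc2OC)ccc1O[Si](C(C)C)(C(C)C)C(C)C | intermediate
12 | (1S,2S)-2-(4-ethynyl-2,6-dimethoxyphenoxy)-1-[3-methoxy-4-(triisopropylsilyloxy)phenyl]propane-1,3-diol (threo) | COc1cc([C@H](O)[C@H](CO)Oc2c(OC)cc(C#C)cc2OC)ccc1O[Si](C(C)C)(C(C)C)C(C)C | intermediate
13 | p-coumaric acid | O=C(O)/C=C/c1ccc(O)cc1 | starting material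
14 | triisopropylsilyl (E)-3-[4-(triisopropylsilyloxy)phenyl]prop-2-enoate (not isolated) | CC(C)[Si](OC(=O)/C=C/c1ccc(O[Si](C(C)C)(C(C)C)C(C)C)cc1)(C(C)C)C(C)C | intermediate
15 | (E)-3-[4-(triisopropylsilyloxy)phenyl]prop-2-enoic acid | O=C(O)/C=C/c1ccc(O[Si](C(C)C)(C(C)C)C(C)C)cc1 | intermediate
16 | (2S,3S)-2-(4-ethynyl-2,6-dimethoxyphenoxy)-3-hydroxy-3-[3-methoxy-4-(triisopropylsilyloxy)phenyl]propyl (E)-3-[4-(triisopropylsilyloxy)phenyl]prop-2-enoate (threo) | COc1cc([C@H](O)[C@H](COC(=O)/C=C/c2ccc(O[Si](C(C)C)(C(C)C)C(C)C)cc2)Oc2c(OC)cc(C#C)cc2OC)ccc1O[Si](C(C)C)(C(C)C)C(C)C | intermediate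
17 | (2S,3R)-3-(chloroacetoxy)-2-(4-ethynyl-2,6-dimethoxyphenoxy)-3-[3-methoxy-4-(triisopropylsilyloxy)phenyl]propyl (E)-3-[4-(triisopropylsilyloxy)phenyl]prop-2-enoate (erythro) | COc1cc([C@@H](OC(=O)CCl)[C@H](COC(=O)/C=C/c2ccc(O[Si](C(C)C)(C(C)C)C(C)C)cc2)Oc2c(OC)cc(C#C)cc2OC)ccc1O[Si](C(C)C)(C(C)C)C(C)C | intermediate
18 | (2S,3R)-2-(4-ethynyl-2,6-dimethoxyphenoxy)-3-hydroxy-3-[3-methoxy-4-(triisopropylsilyloxy)phenyl]propyl (E)-3-[4-(triisopropylsilyloxy)phenyl]prop-2-enoate (erythro; alkyne partner of the key step) | COc1cc([C@@H](O)[C@H](COC(=O)/C=C/c2ccc(O[Si](C(C)C)(C(C)C)C(C)C)cc2)Oc2c(OC)cc(C#C)cc2OC)ccc1O[Si](C(C)C)(C(C)C)C(C)C | intermediate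
19 | phloroglucinol | Oc1cc(O)cc(O)c1 | starting material
20 | 3,5-bis(triisopropylsilyloxy)phenol | Oc1cc(O[Si](C(C)C)(C(C)C)C(C)C)cc(O[Si](C(C)C)(C(C)C)C(C)C)c1 | intermediate
21 | 2-iodo-3,5-bis(triisopropylsilyloxy)phenol (iodophenol partner of the key step) | Oc1cc(O[Si](C(C)C)(C(C)C)C(C)C)cc(O[Si](C(C)C)(C(C)C)C(C)C)c1I | intermediate
22 | ortho-hydroxyaryl ynone: the alkyne terminus of 18 joined to the carbonyl of a 2-hydroxy-4,6-bis(triisopropylsilyloxy)benzoyl group (not isolated) | COc1cc([C@@H](O)[C@H](COC(=O)/C=C/c2ccc(O[Si](C(C)C)(C(C)C)C(C)C)cc2)Oc2c(OC)cc(C#CC(=O)c3c(O)cc(O[Si](C(C)C)(C(C)C)C(C)C)cc3O[Si](C(C)C)(C(C)C)C(C)C)cc2OC)ccc1O[Si](C(C)C)(C(C)C)C(C)C | intermediate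
23 | (E)-β-(diethylamino) enone from addition of diethylamine to ynone 22 (not isolated) | COc1cc([C@@H](O)[C@H](COC(=O)/C=C/c2ccc(O[Si](C(C)C)(C(C)C)C(C)C)cc2)Oc2c(OC)cc(/C(=C\C(=O)c3c(O)cc(O[Si](C(C)C)(C(C)C)C(C)C)cc3O[Si](C(C)C)(C(C)C)C(C)C)N(CC)CC)cc2OC)ccc1O[Si](C(C)C)(C(C)C)C(C)C | intermediate
24 | (2S,3R)-2-{4-[5,7-bis(triisopropylsilyloxy)-4-oxo-4H-chromen-2-yl]-2,6-dimethoxyphenoxy}-3-hydroxy-3-[3-methoxy-4-(triisopropylsilyloxy)phenyl]propyl (E)-3-[4-(triisopropylsilyloxy)phenyl]prop-2-enoate | COc1cc([C@@H](O)[C@H](COC(=O)/C=C/c2ccc(O[Si](C(C)C)(C(C)C)C(C)C)cc2)Oc2c(OC)cc(-c3cc(=O)c4c(O[Si](C(C)C)(C(C)C)C(C)C)cc(O[Si](C(C)C)(C(C)C)C(C)C)cc4o3)cc2OC)ccc1O[Si](C(C)C)(C(C)C)C(C)C | intermediate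
25 | (2S,3R)-2-[4-(5,7-dihydroxy-4-oxo-4H-chromen-2-yl)-2,6-dimethoxyphenoxy]-3-hydroxy-3-(4-hydroxy-3-methoxyphenyl)propyl (E)-3-(4-hydroxyphenyl)prop-2-enoate | COc1cc([C@@H](O)[C@H](COC(=O)/C=C/c2ccc(O)cc2)Oc2c(OC)cc(-c3cc(=O)c4c(O)cc(O)cc4o3)cc2OC)ccc1O | target

**Summary**

Total step count: 14. Longest linear sequence: 10 steps (steps 1, 2, 3, 5, 6, 8, 9, 10, 13, 14).

Steps most likely to fail:

Step 13. Oxidative addition of zerovalent palladium into the hindered, electron-rich C–I bond may be slow. Coupling without CO uptake, capture of the aroylpalladium by the amine, or five-membered closure before the amine has added could then compete with the intended annulation. The fallback forms the ynone without CO and without an aryl iodide. Phloroglucinol 19 would be carboxylated (KHCO3, CO2, water, 50 °C; Kolbe–Schmitt) to 2,4,6-trihydroxybenzoic acid F1. Persilylation (TBSCl, imidazole, DMF) would give tert-butyldimethylsilyl 2,4,6-tris(tert-butyldimethylsilyloxy)benzoate F2. Oxalyl chloride with catalytic DMF in CH2Cl2 would convert the silyl ester directly into 2,4,6-tris(tert-butyldimethylsilyloxy)benzoyl chloride F3. Acyl Sonogashira coupling of this chloride with alkyne 18 (PdCl2(PPh3)2, CuI, Et3N, THF, rt) should give the persilylated ynone F4. Diethylamine would add to it to give the β-(diethylamino) enone F5. TBAF/AcOH would then remove all five silyl groups, and a freed ortho-phenol would close ring C by the same addition–elimination, so the route is rejoined at target 25.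

Step 9. The activated benzylic oxyphosphonium ion may ionise before the carboxylate attacks, or the γ-ester may take part, so that inversion is incomplete and the Cα configuration is eroded. The fallback is a redox inversion. Alcohol 16 would be oxidised with Dess–Martin periodinane (NaHCO3, CH2Cl2) to (S)-2-(4-ethynyl-2,6-dimethoxyphenoxy)-3-[3-methoxy-4-(triisopropylsilyloxy)phenyl]-3-oxopropyl (E)-3-[4-(triisopropylsilyloxy)phenyl]prop-2-enoate F6. Reduction with Zn(BH4)2 in Et2O at −30 °C, under chelation between the ketone and the β-aryloxy oxygen, should deliver hydride to the face that gives the erythro alcohol. The route is rejoined at 18, and steps 9 and 10 are not needed.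

Step 12. Iodination may occur para to the free hydroxyl or a second time, giving regioisomeric or over-iodinated material that is hard to remove. The fallback reverses the order of the two operations. Phloroglucinol 19 would be iodinated first (I2, NaHCO3, THF/H2O, 0 °C) to 2-iodobenzene-1,3,5-triol F7, the only possible mono-iodide. TIPSCl (2 equiv) and imidazole should then silylate the unhindered hydroxyl para to iodine and one of the two equivalent ortho hydroxyls, which rejoins the route at 21.

**Further compounds**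

F1 | step 13 | 2,4,6-trihydroxybenzoic acid | O=C(O)c1c(O)cc(O)cc1O
F2 | step 13 | tert-butyldimethylsilyl 2,4,6-tris(tert-butyldimethylsilyloxy)benzoate | CC(C)(C)[Si](C)(C)OC(=O)c1c(O[Si](C)(C)C(C)(C)C)cc(O[Si](C)(C)C(C)(C)C)cc1O[Si](C)(C)C(C)(C)C
F3 | step 13 | 2,4,6-tris(tert-butyldimethylsilyloxy)benzoyl chloride | O=C(Cl)c1c(O[Si](C)(C)C(C)(C)C)cc(O[Si](C)(C)C(C)(C)C)cc1O[Si](C)(C)C(C)(C)C
F4 | step 13 | persilylated ynone: the alkyne terminus of 18 joined to the carbonyl of a 2,4,6-tris(tert-butyldimethylsilyloxy)benzoyl group | COc1cc([C@@H](O)[C@H](COC(=O)/C=C/c2ccc(O[Si](C(C)C)(C(C)C)C(C)C)cc2)Oc2c(OC)cc(C#CC(=O)c3c(O[Si](C)(C)C(C)(C)C)cc(O[Si](C)(C)C(C)(C)C)cc3O[Si](C)(C)C(C)(C)C)cc2OC)ccc1O[Si](C(C)C)(C(C)C)C(C)C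
F5 | step 13 | (E)-β-(diethylamino) enone from addition of diethylamine to ynone F4 | COc1cc([C@@H](O)[C@H](COC(=O)/C=C/c2ccc(O[Si](C(C)C)(C(C)C)C(C)C)cc2)Oc2c(OC)cc(/C(=C\C(=O)c3c(O[Si](C)(C)C(C)(C)C)cc(O[Si](C)(C)C(C)(C)C)cc3O[Si](C)(C)C(C)(C)C)N(CC)CC)cc2OC)ccc1O[Si](C(C)C)(C(C)C)C(C)C
F6 | step 9 | (S)-2-(4-ethynyl-2,6-dimethoxyphenoxy)-3-[3-methoxy-4-(triisopropylsilyloxy)phenyl]-3-oxopropyl (E)-3-[4-(triisopropylsilyloxy)phenyl]prop-2-enoate | COc1cc(C(=O)[C@H](COC(=O)/C=C/c2ccc(O[Si](C(C)C)(C(C)C)C(C)C)cc2)Oc2c(OC)cc(C#C)cc2OC)ccc1O[Si](C(C)C)(C(C)C)C(C)C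
F7 | step 12 | 2-iodobenzene-1,3,5-triol | Oc1cc(O)c(I)c(O)c1
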